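The seven-membered ring is cut at C9–C10 and C6–C7 (guaiane locants, used throughout). This exploits two features: C10(Me)–C1–C5–C6, spanning the fusion of the five- and seven-membered rings, is a 1,4-keto aldehyde, and C9–C8–C7 with C11 on C7 is an acetoacetate. The key step unites a cis-fused 1,3-dimethoxy-1,4-dimethylhexahydrocyclopenta[c]furan, already carrying C4 and C5 in the final configuration, with a 1,3-bis(silyloxy)diene: one Lewis-acid operation forms both bonds, closes the seven-membered carbocycle and leaves a temporary C6–O–C10 bridge. The rigid bridge then directs the C8 reduction, is opened toward C6=C7, and its C10 terminus becomes the C1=C10 alkene.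

Key step: step 10

Assumption: the four starting materials are catalogue chemicals; C7 of the annulation product is an enolisable β-keto ester centre, drawn with the ester syn to the oxygen bridge, and no later step relies on its configuration.

Step 1
Reactants: 1 2-methylfuran-3-carbaldehyde; 2 2,2-dimethyl-1,3-dioxane-4,6-dione
Product: 5 3-(2-methylfuran-3-yl)propanoic acid, via alkylidene dioxanedione 3 (not isolated), via alkyl dioxanedione 4 (not isolated)
Conditions: HCO2H–Et3N (5:2), 95 °C; aqueous work-up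
Reagents that add atoms: water, O
Why: Knoevenagel condensation, conjugate reduction of the alkylidene by formate and hydrolytic decarboxylation should run as one domino sequence, a known one-flask aldehyde-to-propanoic-acid homologation; no stereocentre is formed.

Step 2
Reactants: 5 3-(2-methylfuran-3-yl)propanoic acid
Product: 7 1-methyl-5,6-dihydro-4H-cyclopenta[c]furan-4-one, via acid chloride 6 (not isolated)
Conditions: (COCl)2, DMF (cat.), CH2Cl2, 0 °C; then SnCl4, CH2Cl2 (0.01 M), −78 → −20 °C
Reagents that add atoms: none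
Why: Intramolecular Friedel–Crafts acylation: the ring carbon on one side of the tether carries the methyl group, so the acylium ion can only close the five-membered ring onto the other neighbouring β-carbon (guaiane C5), while dilution and low temperature hold back intermolecular attack at the free α-position.

Step 3
Reactants: 7 1-methyl-5,6-dihydro-4H-cyclopenta[c]furan-4-one
Product: 9 1,4-dimethyl-6H-cyclopenta[c]furan, via tertiary carbinol 8 (not isolated)
Conditions: MeMgBr, THF, 0 °C; aq. NH4Cl; then TsOH (cat.), CH2Cl2, rt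
Reagents that add atoms: methylmagnesium bromide, C[Mg]Br
Why: Grignard addition gives the tertiary furyl carbinol, which should lose water under trace acid (E1 through a furan-stabilised cation) to the conjugated endocyclic alkene, the more stable isomer.

Step 4
Reactants: 9 1,4-dimethyl-6H-cyclopenta[c]furan
Product: 10 (4S)-1,4-dimethyl-5,6-dihydro-4H-cyclopenta[c]furan
Conditions: [Ir(cod)(L)][B(C6H3(CF3)2)4] (1 mol %; L = tBu-PHOX, antipode giving (S)), H2 (50 bar), CH2Cl2, rt
Reagents that add atoms: none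
Why: Iridium-catalysed asymmetric hydrogenation of an unfunctionalised, aryl-conjugated trisubstituted cyclic alkene with a P,N-ligand; the chiral pocket selects the alkene face and so sets C4 as (S).

Step 5
Reactants: 10 (4S)-1,4-dimethyl-5,6-dihydro-4H-cyclopenta[c]furan
Product: 12 (4S)-1-methoxy-1,4-dimethyl-5,6-dihydro-1H-cyclopenta[c]furan-3(4H)-one, via methoxy hydroperoxide 11 (not isolated)
Conditions: O2, hν, rose bengal, MeOH, −78 °C; concentrate; Ac2O, pyridine, CH2Cl2, 0 °C
Reagents that add atoms: dioxygen, O=O; methanol, CO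
Why: Singlet-oxygen [4+2] cycloaddition to the furan, methanolysis of the endoperoxide at the more substituted carbon C10 and Kornblum–DeLaMare-type dehydration of the secondary hydroperoxide at C6 should give the γ-methoxybutenolide; C10 forms as an inconsequential epimer mixture.

Step 6
Reactants: 12 (4S)-1-methoxy-1,4-dimethyl-5,6-dihydro-1H-cyclopenta[c]furan-3(4H)-one
Product: 13 (3aS,4S,6aR)-1-methoxy-1,4-dimethylhexahydro-3H-cyclopenta[c]furan-3-one (C1 epimers)
Conditions: H2 (20 bar), 5% Rh/Al2O3, EtOAc, rt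
Reagents that add atoms: none
Why: Heterogeneous syn-hydrogenation of the flat tetrasubstituted butenolide alkene from the face opposite the C4 methyl (C6 is trigonal and C10 carries a group on either face, so the methyl is the only facial bias) should set H-1 and H-5 cis to each other and anti to the methyl, which places C4-Me and C6 cis.

Step 7
Reactants: 13 (3aS,4S,6aR)-1-methoxy-1,4-dimethylhexahydro-3H-cyclopenta[c]furan-3-one
Product: 15 (3aS,4S,6aR)-1,3-dimethoxy-1,4-dimethylhexahydro-1H-cyclopenta[c]furan (anomer mixture at C1 and C3), via lactol 14 (not isolated)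
Conditions: i-Bu2AlH (1.1 equiv), CH2Cl2, −78 °C; MeOH, aq. KNaC4H4O6; crude: MeOH, PPTS (cat.), 3 Å sieves, rt
Reagents that add atoms: methanol, CO
Why: Low-temperature lactone-to-lactol reduction stops at the stable aluminate, and acid-catalysed acetalisation in methanol should funnel the lactol into the cis-fused bis-acetal, a sink only the cis-1,5 isomer can reach; C1, C4 and C5 are untouched.

Step 8
Reactants: 16 methyl acetoacetate
Product: 17 methyl 3-[(trimethylsilyl)oxy]but-2-enoate (E/Z)
Conditions: Me3SiCl, Et3N, hexane, rt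
Reagents that add atoms: chlorotrimethylsilane, C[Si](C)(C)Cl
Why: O-Silylation of the β-keto ester enol (silyl enol ether formation); the alkene geometry is irrelevant.

Step 9
Reactants: 17 methyl 3-[(trimethylsilyl)oxy]but-2-enoate
Product: 19 1-methoxy-1,3-bis[(trimethylsilyl)oxy]buta-1,3-diene, via lithium dienolate 18 (not isolated)
Conditions: LiN(i-Pr)2, THF, −78 °C; then Me3SiCl, −78 °C → rt
Reagents that add atoms: chlorotrimethylsilane, C[Si](C)(C)Cl
Why: Kinetic γ-deprotonation of the vinylogous ester and O-silylation of the dienolate is the standard preparation of 1,3-bis(silyloxy)dienes.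

Step 10
Reactants: 15 (3aS,4S,6aR)-1,3-dimethoxy-1,4-dimethylhexahydro-1H-cyclopenta[c]furan; 19 1-methoxy-1,3-bis[(trimethylsilyl)oxy]buta-1,3-diene
Product: 20 methyl (1S,2R,5S,6S,7S,8S)-1,5-dimethyl-9-oxo-11-oxatricyclo[5.3.1.0^{2,6}]undecane-8-carboxylate (guaiane C6–O–C10 bridged 8-oxo 7-carboxylate)
Conditions: 19 (1.5 equiv), Me3SiOTf (0.2 equiv), CH2Cl2, −78 °C; Et3N quench
Reagents that add atoms: none
Why: Me3SiOTf should ionise the more substituted ketal carbon C10 first to a tertiary cyclic oxocarbenium ion, which the terminal diene carbon C9 attacks in a Mukaiyama-type substitution, and a second ionisation at the acetal carbon C6 then lets the internal enol-silane carbon C7 close the ring, each event releasing MeOSiMe3 and regenerating the silyl triflate. The closest known reaction is the Lewis-acid [3+4] annulation of 1,3-bis(silyloxy)dienes with 2,5-dialkoxytetrahydrofurans or 1,4-dicarbonyl compounds to 8-oxabicyclo[3.2.1]octan-3-ones. The seven-membered carbocycle closes in the second event by 7-(enolendo)-exo-trig attack of C7 on the C6 oxocarbenium ion (6-endo with respect to the new oxanone ring), the former furan oxygen staying as the C6–O–C10 bridge. C10 is set by attack on the convex face of the cis-fused bicycle, anti to the cyclopentane (the C4 methyl also lies on the concave face); C6 is then dictated by the tether, since the three-carbon unit must span one face; C7 is set in the closure but remains enolisable. The step needs C9 to bond to C10 and C7 to C6, which the faster ionisation of the tertiary ketal and the higher nucleophilicity of the diene terminus secure, and it needs C1 and C5 to survive, which low temperature and substoichiometric acid favour.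

Step 11
Reactants: 20 methyl (1S,2R,5S,6S,7S,8S)-1,5-dimethyl-9-oxo-11-oxatricyclo[5.3.1.0^{2,6}]undecane-8-carboxylate
Product: 21 methyl (1S,2R,5S,6S,7S,9S)-9-hydroxy-1,5-dimethyl-11-oxatricyclo[5.3.1.0^{2,6}]undecane-8-carboxylate (epimers at the ester carbon, guaiane C7)
Conditions: NaBH4, MeOH, −30 °C
Reagents that add atoms: none
Why: Borohydride reduction of the ketone in the rigid oxabicyclo[3.2.1]octanone: hydride should enter from the face of the oxygen bridge because the opposite face is screened by the endo hydrogens H-1 and H-5, giving the axial C8 alcohol anti to the bridge, which is the target configuration; the C7 epimers converge in the next step.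

Step 12
Reactants: 21 methyl (1S,2R,5S,6S,7S,9S)-9-hydroxy-1,5-dimethyl-11-oxatricyclo[5.3.1.0^{2,6}]undecane-8-carboxylate
Product: 22 methyl (3S,3aR,6S,8S,8aR)-6,8-dihydroxy-3,8-dimethyl-1,2,3,3a,6,7,8,8a-octahydroazulene-5-carboxylate
Conditions: LiN(i-Pr)2 (2.5 equiv), THF, −78 → 0 °C; aq. NH4Cl at −78 °C
Reagents that add atoms: none
Why: E1cB ring opening: in the dianion (C8 alkoxide, C7 ester enolate) oxide cannot leave from C8, so the enolate should expel the bridge oxygen from C6, whose C–O bond lies close to the enolate π-axis, giving the C6=C7 enoate and the C10 alkoxide; C8 is untouched and C7 becomes trigonal.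

Step 13
Reactants: 22 methyl (3S,3aR,6S,8S,8aR)-6,8-dihydroxy-3,8-dimethyl-1,2,3,3a,6,7,8,8a-octahydroazulene-5-carboxylate
Product: 23 methyl (3S,3aS,5S,6S,8S,8aR)-6,8-dihydroxy-3,8-dimethyldecahydroazulene-5-carboxylate
Conditions: [Ir(cod)(PCy3)(py)]PF6 (5 mol %), H2 (1 bar), CH2Cl2, rt
Reagents that add atoms: none
Why: Hydroxyl-directed homogeneous hydrogenation: the cationic iridium catalyst binds the allylic C8–OH and should deliver H2 to the same face of the C6=C7 enoate, so H-7 is cis to O-8 and the ester trans to it, which sets C7 as (S).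

Step 14
Reactants: 23 methyl (3S,3aS,5S,6S,8S,8aR)-6,8-dihydroxy-3,8-dimethyldecahydroazulene-5-carboxylate
Product: 24 methyl (3S,3aS,5S,6S,8S,8aR)-8-hydroxy-3,8-dimethyl-6-[(triethylsilyl)oxy]decahydroazulene-5-carboxylate
Conditions: Et3SiCl, imidazole, CH2Cl2, 0 °C
Reagents that add atoms: chlorotriethylsilane, CC[Si](Cl)(CC)CC
Why: Chemoselective silylation of the secondary C8 alcohol beside the tertiary C10 alcohol (steric discrimination).

Step 15
Reactants: 24 methyl (3S,3aS,5S,6S,8S,8aR)-8-hydroxy-3,8-dimethyl-6-[(triethylsilyl)oxy]decahydroazulene-5-carboxylate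
Product: 25 methyl (3S,3aS,5S,6S)-3,8-dimethyl-6-[(triethylsilyl)oxy]-1,2,3,3a,4,5,6,7-octahydroazulene-5-carboxylate
Conditions: SOCl2, pyridine, CH2Cl2, −40 → 0 °C
Reagents that add atoms: none
Why: Dehydration of the tertiary carbinol through its chlorosulfite: H-1 is trans to the C10 leaving group and its loss gives the most substituted alkene, while loss of H-9 is disfavoured by the inductive pull of the C8 silyloxy group, and the buffered, non-equilibrating medium should prevent migration toward C5.

Step 16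
Reactants: 25 methyl (3S,3aS,5S,6S)-3,8-dimethyl-6-[(triethylsilyl)oxy]-1,2,3,3a,4,5,6,7-octahydroazulene-5-carboxylate
Product: 27 (3S,3aS,5S,6S)-5-(2-hydroxypropan-2-yl)-3,8-dimethyl-1,2,3,3a,4,5,6,7-octahydroazulen-6-ol, via silyl-protected carbinol 26 (not isolated)
Conditions: MeMgBr (5 equiv), THF, 0 °C → rt; then 1 M HCl, THF, 0 °C
Reagents that add atoms: methylmagnesium bromide, C[Mg]Br
Why: Double Grignard addition to the methyl ester builds the C11 dimethyl carbinol (the silyl ether blocks retro-aldol cleavage), and brief dilute acid should remove the triethylsilyl group; no stereocentre is affected.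

Step 17
Reactants: 27 (3S,3aS,5S,6S)-5-(2-hydroxypropan-2-yl)-3,8-dimethyl-1,2,3,3a,4,5,6,7-octahydroazulen-6-ol; 28 (E)-3-(4-acetoxy-3-methoxyphenyl)prop-2-enoic acid
Product: 29 (3S,3aS,5S,6S)-5-(2-hydroxypropan-2-yl)-3,8-dimethyl-1,2,3,3a,4,5,6,7-octahydroazulen-6-yl (E)-3-(4-acetoxy-3-methoxyphenyl)prop-2-enoate
Conditions: EDC·HCl, DMAP (cat.), CH2Cl2, rt
Reagents that add atoms: none
Why: Steglich esterification should acylate the secondary C8 alcohol selectively over the tertiary C11 alcohol with retention at C8, the phenol being masked as its acetate to prevent self-acylation.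

Step 18
Reactants: 29 (3S,3aS,5S,6S)-5-(2-hydroxypropan-2-yl)-3,8-dimethyl-1,2,3,3a,4,5,6,7-octahydroazulen-6-yl (E)-3-(4-acetoxy-3-methoxyphenyl)prop-2-enoate
Product: 30 (3S,3aS,5S,6S)-5-(2-hydroxypropan-2-yl)-3,8-dimethyl-1,2,3,3a,4,5,6,7-octahydroazulen-6-yl (E)-3-(4-hydroxy-3-methoxyphenyl)prop-2-enoate (CNP0241038.1)
Conditions: pyrrolidine (2 equiv), CH2Cl2, 0 °C → rt
Reagents that add atoms: none
Why: Chemoselective aminolysis of the aryl acetate, which is far more electrophilic than the alkyl cinnamate, should release the phenol and give the target.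

Compound list
1 | 2-methylfuran-3-carbaldehyde | Cc1occc1C=O | starting material
2 | 2,2-dimethyl-1,3-dioxane-4,6-dione | CC1(C)OC(=O)CC(=O)O1 | starting material
3 | 2,2-dimethyl-5-[(2-methylfuran-3-yl)methylidene]-1,3-dioxane-4,6-dione | Cc1occc1C=C1C(=O)OC(C)(C)OC1=O | intermediate
4 | 2,2-dimethyl-5-[(2-methylfuran-3-yl)methyl]-1,3-dioxane-4,6-dione | Cc1occc1CC1C(=O)OC(C)(C)OC1=O | intermediate
5 | 3-(2-methylfuran-3-yl)propanoic acid | Cc1occc1CCC(=O)O | intermediate
6 | 3-(2-methylfuran-3-yl)propanoyl chloride | Cc1occc1CCC(Cl)=O | intermediate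
7 | 1-methyl-5,6-dihydro-4H-cyclopenta[c]furan-4-one | Cc1occ2c1CCC2=O | intermediate
8 | 1,4-dimethyl-5,6-dihydro-4H-cyclopenta[c]furan-4-ol (racemic) | Cc1occ2c1CCC2(C)O | intermediate
9 | 1,4-dimethyl-6H-cyclopenta[c]furan | Cc1occ2c1CC=C2C | intermediate
10 | (4S)-1,4-dimethyl-5,6-dihydro-4H-cyclopenta[c]furan | Cc1occ2c1CC[C@@H]2C | intermediate
11 | (4S)-3-hydroperoxy-1-methoxy-1,4-dimethyl-3,4,5,6-tetrahydro-1H-cyclopenta[c]furan (C1/C3 isomer mixture) | COC1(C)OC(OO)C2=C1CC[C@@H]2C | intermediate
12 | (4S)-1-methoxy-1,4-dimethyl-5,6-dihydro-1H-cyclopenta[c]furan-3(4H)-one (C1 epimers) | COC1(C)OC(=O)C2=C1CC[C@@H]2C | intermediate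
13 | (3aS,4S,6aR)-1-methoxy-1,4-dimethylhexahydro-3H-cyclopenta[c]furan-3-one (C1 epimers; H-3a, H-4, H-6a all cis) | O=C1OC(C)(OC)[C@@H]2CC[C@H](C)[C@H]12 | intermediate
14 | (3aS,4S,6aR)-1-methoxy-1,4-dimethylhexahydro-1H-cyclopenta[c]furan-3-ol (anomers) | OC1OC(C)(OC)[C@@H]2CC[C@H](C)[C@H]12 | intermediate
15 | (3aS,4S,6aR)-1,3-dimethoxy-1,4-dimethylhexahydro-1H-cyclopenta[c]furan (anomers at C1 and C3) | COC1OC(C)(OC)[C@@H]2CC[C@H](C)[C@H]12 | intermediate
16 | methyl acetoacetate | COC(=O)CC(C)=O | starting material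
17 | methyl 3-[(trimethylsilyl)oxy]but-2-enoate (E/Z) | COC(=O)C=C(C)O[Si](C)(C)C | intermediate
18 | lithium 1-methoxy-3-[(trimethylsilyl)oxy]buta-1,3-dien-1-olate | [Li+].COC([O-])=CC(=C)O[Si](C)(C)C | intermediate
19 | 1-methoxy-1,3-bis[(trimethylsilyl)oxy]buta-1,3-diene | COC(O[Si](C)(C)C)=CC(=C)O[Si](C)(C)C | intermediate
20 | methyl (1S,2R,5S,6S,7S,8S)-1,5-dimethyl-9-oxo-11-oxatricyclo[5.3.1.0^{2,6}]undecane-8-carboxylate | COC(=O)[C@@H]1C(=O)C[C@]2(C)O[C@H]1[C@H]3[C@@H](C)CC[C@@H]23 | intermediate
21 | methyl (1S,2R,5S,6S,7S,9S)-9-hydroxy-1,5-dimethyl-11-oxatricyclo[5.3.1.0^{2,6}]undecane-8-carboxylate (hydroxyl anti to the oxygen bridge; epimers at C8 of this name) | COC(=O)C1[C@@H](O)C[C@]2(C)O[C@H]1[C@H]3[C@@H](C)CC[C@@H]23 | intermediate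
22 | methyl (3S,3aR,6S,8S,8aR)-6,8-dihydroxy-3,8-dimethyl-1,2,3,3a,6,7,8,8a-octahydroazulene-5-carboxylate | O[C@H]1C[C@](C)(O)[C@@H]2CC[C@H](C)[C@@H]2C=C1C(=O)OC | intermediate
23 | methyl (3S,3aS,5S,6S,8S,8aR)-6,8-dihydroxy-3,8-dimethyldecahydroazulene-5-carboxylate | O[C@H]1C[C@](C)(O)[C@@H]2CC[C@H](C)[C@@H]2C[C@@H]1C(=O)OC | intermediate
24 | methyl (3S,3aS,5S,6S,8S,8aR)-8-hydroxy-3,8-dimethyl-6-[(triethylsilyl)oxy]decahydroazulene-5-carboxylate | CC[Si](CC)(CC)O[C@H]1C[C@](C)(O)[C@@H]2CC[C@H](C)[C@@H]2C[C@@H]1C(=O)OC | intermediate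
25 | methyl (3S,3aS,5S,6S)-3,8-dimethyl-6-[(triethylsilyl)oxy]-1,2,3,3a,4,5,6,7-octahydroazulene-5-carboxylate | CC[Si](CC)(CC)O[C@H]1CC(C)=C2CC[C@H](C)[C@@H]2C[C@@H]1C(=O)OC | intermediate
26 | 2-[(3S,3aS,5S,6S)-3,8-dimethyl-6-[(triethylsilyl)oxy]-1,2,3,3a,4,5,6,7-octahydroazulen-5-yl]propan-2-ol | CC[Si](CC)(CC)O[C@H]1CC(C)=C2CC[C@H](C)[C@@H]2C[C@@H]1C(C)(C)O | intermediate
27 | (3S,3aS,5S,6S)-5-(2-hydroxypropan-2-yl)-3,8-dimethyl-1,2,3,3a,4,5,6,7-octahydroazulen-6-ol | O[C@H]1CC(C)=C2CC[C@H](C)[C@@H]2C[C@@H]1C(C)(C)O | intermediate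
28 | (E)-3-(4-acetoxy-3-methoxyphenyl)prop-2-enoic acid | COc1cc(/C=C/C(=O)O)ccc1OC(C)=O | starting material
29 | (3S,3aS,5S,6S)-5-(2-hydroxypropan-2-yl)-3,8-dimethyl-1,2,3,3a,4,5,6,7-octahydroazulen-6-yl (E)-3-(4-acetoxy-3-methoxyphenyl)prop-2-enoate | COc1cc(/C=C/C(=O)O[C@H]2CC(C)=C3CC[C@H](C)[C@@H]3C[C@@H]2C(C)(C)O)ccc1OC(C)=O | intermediate
30 | (3S,3aS,5S,6S)-5-(2-hydroxypropan-2-yl)-3,8-dimethyl-1,2,3,3a,4,5,6,7-octahydroazulen-6-yl (E)-3-(4-hydroxy-3-methoxyphenyl)prop-2-enoate | COc1cc(/C=C/C(=O)O[C@H]2CC(C)=C3CC[C@H](C)[C@@H]3C[C@@H]2C(C)(C)O)ccc1O | target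

Total step count: 18. Longest linear sequence: 16 steps (steps 1–7 and 10–18); steps 8–9 are the two-step branch to the diene.

Steps most likely to fail

Step 10. After the first C–C bond, the C6 oxocarbenium ion may be captured by the enol oxygen instead of C7, or the C10 cation may shed a proton to an enol ether before it is attacked; prolonged acid could also erode C5 through a C5=C6 enol ether. The fallback sets out from 15 and 19 and makes the two bonds by different mechanisms. The same silyl triflate at −78 °C with a cold amine quench is used only for the first substitution, aiming at the mono-adduct methyl 4-[(1S,3aS,4S,6aR)-3-methoxy-1,4-dimethylhexahydro-1H-cyclopenta[c]furan-1-yl]-3-oxobutanoate F1. Aqueous acetic acid in THF then unmasks the remaining acetal to the lactol methyl 4-[(1S,3aS,4S,6aR)-3-hydroxy-1,4-dimethylhexahydro-1H-cyclopenta[c]furan-1-yl]-3-oxobutanoate F2. Piperidinium acetate in toluene should bring about an intramolecular Knoevenagel condensation of C7 with the C6 aldehyde of the open lactol, followed by oxa-Michael addition of the C10 hydroxyl, the way lactols are C-glycosylated by 1,3-dicarbonyl compounds. This comes back to the route at 20.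

Step 15. Proton loss from the C10 cation or chlorosulfite may go toward C9 or the methyl group instead of C1, and the ester carbonyl may capture the cation as a bridged lactone. The fallback sets out from 24: dehydration is run without regard to regiochemistry and the alkene mixture is not separated. It holds 25 beside its Δ9 isomer methyl (3S,3aS,5S,6S,8aR)-3,8-dimethyl-6-[(triethylsilyl)oxy]-1,2,3,3a,4,5,6,8a-octahydroazulene-5-carboxylate F3 and its exocyclic isomer methyl (3S,3aS,5S,6S,8aR)-3-methyl-8-methylidene-6-[(triethylsilyl)oxy]decahydroazulene-5-carboxylate F4. The mixture is submitted to cobalt-hydride hydrogen-atom-transfer isomerisation (Co(salen)Cl with salen = N,N'-bis(3,5-di-tert-butylsalicylidene)cyclohexane-1,2-diamine dianion, PhSiH3 cat., benzene, rt). All three isomers share the tertiary C10 radical, the tetrasubstituted alkene is the slowest to re-enter, and no cation that could move the double bond toward C5 is formed, so the mixture should drain to 25, where the route is rejoined.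

Step 12. The elimination may stall because the C6–O bond is only partly aligned with the enolate, or the C8 alkoxide may undergo retro-aldol cleavage on warming. The fallback sets out from 20 and opens the bridge at the ketone stage by push–pull activation: Me3SiOTf (2.2 equiv) and Et3N in CH2Cl2 at 0 °C, as used for 8-oxabicyclo[3.2.1]octan-3-ones, should give methyl (3S,3aR,8S,8aR)-3,8-dimethyl-6-oxo-8-[(trimethylsilyl)oxy]-1,2,3,3a,6,7,8,8a-octahydroazulene-5-carboxylate F5. Because the bicycle no longer controls C8, the ketone is then reduced under reagent control by Corey–Bakshi–Shibata reduction (2-methyl-CBS-oxazaborolidine antipode chosen for 8S, BH3·SMe2, THF, −40 °C) to methyl (3S,3aR,6S,8S,8aR)-6-hydroxy-3,8-dimethyl-8-[(trimethylsilyl)oxy]-1,2,3,3a,6,7,8,8a-octahydroazulene-5-carboxylate F6. K2CO3 in MeOH removes the silyl ether and the route is rejoined at 22.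

Further compounds
F1 | step 10 | methyl 4-[(1S,3aS,4S,6aR)-3-methoxy-1,4-dimethylhexahydro-1H-cyclopenta[c]furan-1-yl]-3-oxobutanoate | COC1O[C@@](C)(CC(=O)CC(=O)OC)[C@@H]2CC[C@H](C)[C@H]12
F2 | step 10 | methyl 4-[(1S,3aS,4S,6aR)-3-hydroxy-1,4-dimethylhexahydro-1H-cyclopenta[c]furan-1-yl]-3-oxobutanoate | OC1O[C@@](C)(CC(=O)CC(=O)OC)[C@@H]2CC[C@H](C)[C@H]12
F3 | step 15 | methyl (3S,3aS,5S,6S,8aR)-3,8-dimethyl-6-[(triethylsilyl)oxy]-1,2,3,3a,4,5,6,8a-octahydroazulene-5-carboxylate | CC[Si](CC)(CC)O[C@H]1C=C(C)[C@@H]2CC[C@H](C)[C@@H]2C[C@@H]1C(=O)OC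
F4 | step 15 | methyl (3S,3aS,5S,6S,8aR)-3-methyl-8-methylidene-6-[(triethylsilyl)oxy]decahydroazulene-5-carboxylate | CC[Si](CC)(CC)O[C@H]1CC(=C)[C@@H]2CC[C@H](C)[C@@H]2C[C@@H]1C(=O)OC
F5 | step 12 | methyl (3S,3aR,8S,8aR)-3,8-dimethyl-6-oxo-8-[(trimethylsilyl)oxy]-1,2,3,3a,6,7,8,8a-octahydroazulene-5-carboxylate | O=C1C[C@](C)(O[Si](C)(C)C)[C@@H]2CC[C@H](C)[C@@H]2C=C1C(=O)OC
F6 | step 12 | methyl (3S,3aR,6S,8S,8aR)-6-hydroxy-3,8-dimethyl-8-[(trimethylsilyl)oxy]-1,2,3,3a,6,7,8,8a-octahydroazulene-5-carboxylate | O[C@H]1C[C@](C)(O[Si](C)(C)C)[C@@H]2CC[C@H](C)[C@@H]2C=C1C(=O)OC
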